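- Substrate goes far faster on Wednesday's run than on Monday's: the first-order constant reads 0.0599 /min at 90 °C against 8.71 × 10⁻⁴ /min at 55 °C.

| flask | substrate | first nucleophile | second nucleophile | temperature | remark | time |
|---|---|---|---|---|---|---|
| Monday's | 0.011 M | 0.90 equiv | 1.2 equiv | 55 °C | run made earlier |  |
| Wednesday's | 0.011 M | 1.4 equiv | 1.2 equiv | 90 °C | run made earlier |  |
| north | 0.011 M | 1.80 equiv | 1.20 equiv | 120 °C |  | 40 min |
| west | 0.011 M | 1.80 equiv | 1.20 equiv | 60 °C |  | 40 min |
| north-east | 0.011 M | 1.80 equiv | 1.20 equiv | 90 °C |  | 40 min |

| run | time / min | target / % | substrate / % |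
|---|---|---|---|
| Monday's | 60.0 | 3.1 | 95.2 |
| Monday's | 90.0 | 3.7 | 91.4 |
| Monday's | 150 | 6.0 | 86.3 |
| Monday's | 240 | 9.5 | 80.9 |
| Monday's | 360 | 12.3 | 73.7 |
| Monday's | 480 | 14.6 | 66.2 |
| Monday's | 720 | 17.3 | 53.4 |
| Wednesday's | 12.0 | 26.0 | 49.4 |
| Wednesday's | 20.0 | 27.5 | 30.7 |
| Wednesday's | 25.0 | 26.9 | 21.7 |
| Wednesday's | 40.0 | 18.7 | 9.1 |
| Wednesday's | 60.0 | 10.0 | 2.9 |
| Wednesday's | 80.0 | 5.1 | 1.4 |
| Wednesday's | 120 | 0.9 | 0.6 |

(scatter of a reading: 0.5 percentage points)

- which flask leads in amount of target, in percent of the substrate charged ("all alike" within 1.5 percentage points) (north / west / north-east / all alike)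
- how much target is there at the end, in percent of the substrate charged: north
- how much target is there at the end, in percent of the substrate charged: west
- how much target is there at the end, in percent of the substrate charged: north-east

- percentages count the substrate that a species holds: one side product counts as two
- what may be going on: substrate -> intermediate; first nucleophile + intermediate -> target; second nucleophile + intermediate -> other capture product; target -> over-reaction product; substrate + target -> side product

- Build west in my own reckoning, starting with the main step. A straight line through ln k against temperature gives 0.00159 /min at 60 °C. So west loses 6.18 % of its substrate in 40 min.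
- Now add capture. The capture share is the part of the lost substrate that becomes target, which chemists call selectivity.
- Wednesday's target tail, from 60.0 min to 120 min, gives a decay constant of 0.0401 /min.
- Replace the rising target curve by a mean of 0.5 times its last reading. The 12.0 min reading then gives a share of 0.638.
- The same sum at 20.0 min gives 0.556, which is less than the share at 12.0 min. So I use the earlier reading, the shorter stretch of curve.
- Take the ratio of charges for [first nucleophile]/[second nucleophile]. The selectivity factor is then 1.51, and at 1.80 equiv against 1.20 equiv the capture share is 0.693.
- That puts west at 4.28 % before decay.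
- Last comes decay. I assume it scales with temperature as substrate loss does, which gives 0.00107 /min at 60 °C. West then stands at 4.19 %.
- North-east shares Wednesday's temperature, and the proposed substrate step holds no nucleophile. So I scale Wednesday's 18.7 % at 40.0 min by the two shares, which gives 20.3 %.
- North needs the line extended to 120 °C, where a substrate constant of 2.25 /min makes target's estimated lifetime 0.664 min, much shorter than the 40 min run.
- The forecast names north-east as leader, with 0 % for north, 4.4 % for west and 20.5 % for north-east, slightly above my two non-zero figures. For north it says “everything forms within minutes, then target is destroyed”.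
- The flasks give 0 % for north, 4.54 % for west and 21.1 % for north-east, so north-east leads. North-east leads with less target than the 30.1 % it held at 20.0 min.

    substrate → intermediate (k = 9.80 × 10⁻⁴ /s, Ea = 120 kJ/mol)
    first nucleophile + intermediate → target (k = 23.0 /M/s, Ea = 48.0 kJ/mol)
    second nucleophile + intermediate → other capture product (k = 11.0 /M/s, Ea = 47.0 kJ/mol)
    target → over-reaction product (k = 7.40 × 10⁻⁴ /s, Ea = 105 kJ/mol)
    substrate + target → side product (k = 0.00730 /M/s, Ea = 84.0 kJ/mol)
    (constants at 90 °C)

- West's 4.54 % against 6.39 % of substrate lost makes a ratio of 0.711, beside the capture share of 0.693. Now read west later, at 1.5 h, with substrate at 86.1 %. The capture share and the decay term give 9.17 %, and that neighbouring flask holds 9.26 % of target.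

(The earlier runs and the new flask are calculated on assumed constants; scatter was added.)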